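**Retrosynthetic overview**
- Target 19 ← removal of three MOM groups from 18 ← stereoretentive C3–B to C3–OH oxidation of the 3-borylflavan 17.
- The strategy rests on the dihydropyran C ring with its trans C2-aryl and C3-oxygen. O1–C8a–C4a–C4 is the A-ring o-quinone methide 16, and C2=C3 is the E-alkene of styrylboronate 15, with Bpin standing in for the C3 hydroxyl. The disconnections are O1–C2 and C3–C4, an oxa-[4+2].
- 16 ← salicyl alcohol 8 ← salicylaldehyde 7 ← aromatic Claisen rearrangement of the 1,1-dimethylallyl ether 5 (places the C8 prenyl group) ← 2 ← 2,4,6-trihydroxybenzaldehyde 1.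
- 15 ← boron-Wittig olefination of aldehyde 11 with 12, the 4-OH carried as an allyl ether ← 3,4-dihydroxybenzaldehyde 9.
- Ring order: the A and B rings are bought; the pyran C ring is the only ring formed, in step 10.

Key step: step 10

Assumption: the sense of induction of the phosphoric acid cannot be predicted with confidence, so the catalyst enantiomer is not assigned in advance and would be settled by the first correlation with the natural (2R,3S) series.

Step 1
Reactants: 1 2,4,6-trihydroxybenzaldehyde
Product: 2 2-hydroxy-4,6-bis(methoxymethoxy)benzaldehyde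
Conditions: MOMCl (2.3 equiv), i-Pr2NEt, CH2Cl2, 0 °C → rt
Reagents that add atoms: chloromethyl methyl ether, COCCl
Why: Williamson-type O-alkylation stops at the bis-ether because the last ortho hydroxyl is locked in a hydrogen bond to the formyl group and is the least nucleophilic.

Step 2
Reactants: 2 2-hydroxy-4,6-bis(methoxymethoxy)benzaldehyde; 3 3-chloro-3-methylbut-1-yne
Product: 4 2-[(2-methylbut-3-yn-2-yl)oxy]-4,6-bis(methoxymethoxy)benzaldehyde
Conditions: DBU, CuCl2·2H2O (cat.), MeCN, 0 °C → rt
Reagents that add atoms: none
Why: Copper-catalysed propargylic substitution (copper acetylide activation of the tertiary propargylic chloride) O-alkylates phenols with tertiary electrophiles that cannot react by SN2, and only one hydroxyl is free.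

Step 3
Reactants: 4 2-[(2-methylbut-3-yn-2-yl)oxy]-4,6-bis(methoxymethoxy)benzaldehyde
Product: 5 2-[(2-methylbut-3-en-2-yl)oxy]-4,6-bis(methoxymethoxy)benzaldehyde
Conditions: H2 (1 atm), Lindlar catalyst, quinoline, EtOAc, rt
Reagents that add atoms: none
Why: Lindlar semihydrogenation takes the terminal alkyne to the vinyl group and should leave the aldehyde, the aryl ether and the MOM acetals untouched.

Step 4
Reactants: 5 2-[(2-methylbut-3-en-2-yl)oxy]-4,6-bis(methoxymethoxy)benzaldehyde
Product: 7 2-hydroxy-4,6-bis(methoxymethoxy)-3-(3-methylbut-2-en-1-yl)benzaldehyde, via ortho-dienone 6 (not isolated)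
Conditions: PhNEt2, 140 °C, Ar
Reagents that add atoms: none
Why: Aromatic Claisen [3,3] rearrangement moves the tertiary allyl group with allylic inversion to the only unsubstituted ortho carbon, and tautomerisation of the dienone gives the linear prenyl group at the carbon that becomes C8.

Step 5
Reactants: 7 2-hydroxy-4,6-bis(methoxymethoxy)-3-(3-methylbut-2-en-1-yl)benzaldehyde
Product: 8 2-(hydroxymethyl)-3,5-bis(methoxymethoxy)-6-(3-methylbut-2-en-1-yl)phenol
Conditions: NaBH4, THF/MeOH, 0 °C; pH 7 buffer work-up, used without storage
Reagents that add atoms: none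
Why: Borohydride reduction of the salicylaldehyde gives the salicyl alcohol, and a neutral work-up avoids premature ionisation of this electron-rich benzylic alcohol.

Step 6
Reactants: 9 3,4-dihydroxybenzaldehyde
Product: 10 4-(prop-2-en-1-yloxy)-3-hydroxybenzaldehyde
Conditions: allyl bromide (1.1 equiv), NaHCO3, NaI (cat.), DMF, 40 °C
Reagents that add atoms: allyl bromide, C=CCBr
Why: Williamson etherification is selective because only the 4-OH, para to the formyl group and the more acidic one, is deprotonated by bicarbonate.

Step 7
Reactants: 10 4-(prop-2-en-1-yloxy)-3-hydroxybenzaldehyde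
Product: 11 4-(prop-2-en-1-yloxy)-3-(methoxymethoxy)benzaldehyde
Conditions: MOMCl, i-Pr2NEt, CH2Cl2, 0 °C → rt
Reagents that add atoms: chloromethyl methyl ether, COCCl
Why: Standard MOM etherification of the one remaining phenol.

Step 8
Reactants: 11 4-(prop-2-en-1-yloxy)-3-(methoxymethoxy)benzaldehyde; 12 bis[(pinacolato)boryl]methane
Product: 14 (E)-2-[4-(prop-2-en-1-yloxy)-3-(methoxymethoxy)styryl]-4,4,5,5-tetramethyl-1,3,2-dioxaborolane, via lithiated gem-diboronate 13 (not isolated)
Conditions: 12, LiTMP, THF, 0 °C; then 11, −78 °C → rt; H2O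
Reagents that add atoms: none
Why: Boron-Wittig olefination: the α-boryl carbanion adds to the non-enolisable aldehyde and syn B–O elimination gives the E-alkenylboronate, the 4-oxygen being masked so that no phenoxide deactivates the aldehyde.

Step 9
Reactants: 14 (E)-2-[4-(prop-2-en-1-yloxy)-3-(methoxymethoxy)styryl]-4,4,5,5-tetramethyl-1,3,2-dioxaborolane
Product: 15 (E)-2-[4-hydroxy-3-(methoxymethoxy)styryl]-4,4,5,5-tetramethyl-1,3,2-dioxaborolane
Conditions: Pd(PPh3)4 (cat.), morpholine, THF, rt
Reagents that add atoms: none
Why: Palladium(0)-catalysed deallylation (Tsuji–Trost allyl transfer to morpholine) frees the phenol under neutral conditions that should leave the alkenylboronate, which is not activated without base, and the MOM acetal intact.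

Step 10
Reactants: 8 2-(hydroxymethyl)-3,5-bis(methoxymethoxy)-6-(3-methylbut-2-en-1-yl)phenol; 15 (E)-2-[4-hydroxy-3-(methoxymethoxy)styryl]-4,4,5,5-tetramethyl-1,3,2-dioxaborolane
Product: 17 (2S,3S)-2-[4-hydroxy-3-(methoxymethoxy)phenyl]-5,7-bis(methoxymethoxy)-8-(3-methylbut-2-en-1-yl)-3-(4,4,5,5-tetramethyl-1,3,2-dioxaborolan-2-yl)chromane (2,3-trans; same spatial arrangement as the (2R,3S) target because boron lowers the rank of C3 at C2), via o-quinone methide 16 (not isolated)
Conditions: TRIP (10 mol%, used as whichever enantiomer delivers (2S,3S)-17), 5 Å MS, PhMe, 0 °C → rt; slow addition of 8 to 15 (2 equiv)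
Reagents that add atoms: none
Why: Proposed new method: the phosphoric acid should dehydrate the electron-rich salicyl alcohol 8 to o-quinone methide 16 and hold it as a hydrogen-bonded oxa-diene, while its phosphoryl oxygen binds the free 4-OH of 15, which raises the nucleophilicity of the styrene and brings both partners into one chiral pocket. The boron-bearing alkene carbon attacks the exocyclic methylene (C3–C4) and the para-hydroxybenzylic cation, or its p-quinone methide tautomer, is captured by the A-ring oxygen (O1–C2), so the pyran closes as the six-membered ring of an inverse-demand oxa-[4+2] cycloaddition, in the stepwise limit a 6-exo-trig oxa-1,6-addition. The closest known reaction type is the chiral phosphoric acid-catalysed [4+2] cycloaddition of in situ o-quinone methides with hydroxystyrenes, together with the uncatalysed flavan-forming cycloaddition of o-quinone methides with β-substituted styrenes; an alkenylboronate has not been used as the 2π partner. C3 is set in the C–C bond-forming event by the alkene face that the phosphate-bound quinone methide meets (catalyst control through the two hydrogen bonds), and C2 follows from suprafacial addition to the E-alkene, which is also the diequatorial, thermodynamically preferred trans arrangement. The regiochemistry needed is secured by the para-oxygenated aryl group, which alone can stabilise the developing cation, so boron ends up at C3. The chemoselectivity needed, ring closure in place of boron loss from the β-boryl cation (alkenyl transfer) and in place of self-condensation of 16, should be secured by the weakly Lewis-acidic pinacol ester, the absence of base, molecular sieves and slow addition of 8 to an excess of 15.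

Step 11
Reactants: 17 (2S,3S)-3-boryl-5,7,3'-tri-O-MOM-8-prenylflavan
Product: 18 (2R,3S)-2-[4-hydroxy-3-(methoxymethoxy)phenyl]-5,7-bis(methoxymethoxy)-8-(3-methylbut-2-en-1-yl)chroman-3-ol
Conditions: NaBO3·4H2O, THF/H2O, 0 °C → rt
Reagents that add atoms: sodium perborate (hydrate; dimeric anion shown), [Na+].[Na+].O[B-]1(O)OO[B-](O)(O)OO1
Why: Oxidation of the secondary alkylboronate proceeds by 1,2-migration of C3 from boron to oxygen with retention, so the C3–OH stays trans to the aryl group, and perborate is mild enough for the prenyl alkene, the phenol and the base-sensitive C2.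

Step 12
Reactants: 18 (2R,3S)-5,7,3'-tri-O-MOM-8-prenylcatechin
Product: 19 8-prenylcatechin, (2R,3S)-2-(3,4-dihydroxyphenyl)-8-(3-methylbut-2-en-1-yl)chromane-3,5,7-triol
Conditions: 3 M HCl (aq)/MeOH, rt → 40 °C, Ar
Reagents that add atoms: none
Why: Acid-catalysed transacetalisation of the three aryl MOM ethers to methanol is the established deprotection for prenylated polyphenols, and dilute acid at moderate temperature should spare the prenyl group and both stereocentres.

**Compound list**
1 | 2,4,6-trihydroxybenzaldehyde | O=Cc1c(O)cc(O)cc1O | starting material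
2 | 2-hydroxy-4,6-bis(methoxymethoxy)benzaldehyde | COCOc1cc(O)c(C=O)c(OCOC)c1 | intermediate
3 | 3-chloro-3-methylbut-1-yne | CC(C)(Cl)C#C | starting material
4 | 2-[(2-methylbut-3-yn-2-yl)oxy]-4,6-bis(methoxymethoxy)benzaldehyde | C#CC(C)(C)Oc1cc(OCOC)cc(OCOC)c1C=O | intermediate
5 | 2-[(2-methylbut-3-en-2-yl)oxy]-4,6-bis(methoxymethoxy)benzaldehyde | C=CC(C)(C)Oc1cc(OCOC)cc(OCOC)c1C=O | intermediate
6 | 2,4-bis(methoxymethoxy)-5-(3-methylbut-2-en-1-yl)-6-oxocyclohexa-1,3-diene-1-carbaldehyde (racemic ortho-dienone, not isolated) | CC(C)=CCC1C(=O)C(C=O)=C(OCOC)C=C1OCOC | intermediate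
7 | 2-hydroxy-4,6-bis(methoxymethoxy)-3-(3-methylbut-2-en-1-yl)benzaldehyde | CC(C)=CCc1c(O)c(C=O)c(OCOC)cc1OCOC | intermediate
8 | 2-(hydroxymethyl)-3,5-bis(methoxymethoxy)-6-(3-methylbut-2-en-1-yl)phenol | CC(C)=CCc1c(OCOC)cc(OCOC)c(CO)c1O | intermediate
9 | 3,4-dihydroxybenzaldehyde | O=Cc1ccc(O)c(O)c1 | starting material
10 | 4-(prop-2-en-1-yloxy)-3-hydroxybenzaldehyde | C=CCOc1ccc(C=O)cc1O | intermediate
11 | 4-(prop-2-en-1-yloxy)-3-(methoxymethoxy)benzaldehyde | C=CCOc1ccc(C=O)cc1OCOC | intermediate
12 | bis[(pinacolato)boryl]methane | CC1(C)OB(CB2OC(C)(C)C(C)(C)O2)OC1(C)C | starting material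
13 | lithio-bis[(pinacolato)boryl]methane (not isolated) | [Li]C(B1OC(C)(C)C(C)(C)O1)B1OC(C)(C)C(C)(C)O1 | intermediate
14 | (E)-2-[4-(prop-2-en-1-yloxy)-3-(methoxymethoxy)styryl]-4,4,5,5-tetramethyl-1,3,2-dioxaborolane | C=CCOc1ccc(/C=C/B2OC(C)(C)C(C)(C)O2)cc1OCOC | intermediate
15 | (E)-2-[4-hydroxy-3-(methoxymethoxy)styryl]-4,4,5,5-tetramethyl-1,3,2-dioxaborolane | CC1(C)OB(/C=C/c2ccc(O)c(OCOC)c2)OC1(C)C | intermediate
16 | 3,5-bis(methoxymethoxy)-6-methylidene-2-(3-methylbut-2-en-1-yl)cyclohexa-2,4-dien-1-one (o-quinone methide, not isolated) | C=C1C(OCOC)=CC(OCOC)=C(CC=C(C)C)C1=O | intermediate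
17 | (2S,3S)-2-[4-hydroxy-3-(methoxymethoxy)phenyl]-5,7-bis(methoxymethoxy)-8-(3-methylbut-2-en-1-yl)-3-(4,4,5,5-tetramethyl-1,3,2-dioxaborolan-2-yl)chromane (2,3-trans) | CC(C)=CCc1c(OCOC)cc(OCOC)c2c1O[C@H](c1ccc(O)c(OCOC)c1)[C@@H](B1OC(C)(C)C(C)(C)O1)C2 | intermediate
18 | (2R,3S)-2-[4-hydroxy-3-(methoxymethoxy)phenyl]-5,7-bis(methoxymethoxy)-8-(3-methylbut-2-en-1-yl)chroman-3-ol | CC(C)=CCc1c(OCOC)cc(OCOC)c2c1O[C@H](c1ccc(O)c(OCOC)c1)[C@@H](O)C2 | intermediate
19 | 8-prenylcatechin, (2R,3S)-2-(3,4-dihydroxyphenyl)-8-(3-methylbut-2-en-1-yl)chromane-3,5,7-triol | CC(C)=CCc1c(O)cc(O)c2c1O[C@H](c1ccc(O)c(O)c1)[C@@H](O)C2 | target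

**Step count and risks**
Total step count: 12. Longest linear sequence: 8 steps (steps 1–5, 10, 11, 12); the boronate arm is steps 6–9.

Steps most likely to fail:

1. Step 10 (Proposed new method). What may go wrong:
- The β-boryl cation may lose boron, giving alkenyl transfer instead of ring closure.
- Facial discrimination may be poor because the hydrogen-bonding hydroxyl is remote from the reacting alkene carbon.
- The quinone methide may self-condense at the free A-ring position.
- Ionisation of the primary benzylic alcohol may be slow.

Fallback: it sets out from salicylaldehyde 7 and boronate 15 and comes back at 17. KHF2 in aqueous MeOH would turn 15 into potassium (E)-[4-hydroxy-3-(methoxymethoxy)styryl]trifluoroborate F1. Heating F1 with 7 and dibenzylamine would give racemic 2-[4-hydroxy-3-(methoxymethoxy)phenyl]-5,7-bis(methoxymethoxy)-8-(3-methylbut-2-en-1-yl)-2H-chromene F2; this is a Petasis-type alkenyl transfer to the iminium ion, followed by loss of the amine and oxa-6π electrocyclisation of the vinyl o-quinone methide. Copper(I)-catalysed enantioselective protoboration of the styrenic C3=C4 bond of F2 (CuCl, chiral bisphosphine, B2pin2, NaOt-Bu, MeOH) would then be run as a kinetic resolution. The ligand is chosen so that the enantiomer with the C2 configuration of the target reacts faster. Boron is placed at C3 anti to the C2 aryl group, the unactivated prenyl alkene is left alone, and 17 is delivered at the cost of at most half of the material.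

2. Step 12. What may go wrong:
- Acid-induced cyclisation of the prenyl group onto the freed 7-OH.
- Epimerisation at C2 through benzylic ionisation assisted by the 4'-OH.
- Air oxidation of the catechol.

Fallback: it sets out from 18 and comes back at 19. TMSOTf and 2,2'-bipyridyl in MeCN (0 °C → rt) would exchange the three aryl MOM acetals for silyl ethers under buffered, non-protic conditions and silylate the two free hydroxyls. This gives (2R,3S)-3,5,7,3',4'-pentakis-O-(trimethylsilyl)-8-prenylcatechin F3. Brief stirring with water and dilute citric acid in THF would then hydrolyse the silyl ethers to 19.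

3. Step 2. What may go wrong:
- Sluggish O-alkylation of the hydrogen-bonded, hindered phenol.
- Elimination of the tertiary chloride.
- Competing C-alkylation of the electron-rich ring.

Fallback: it sets out from 2 and comes back at 5. Palladium(0)-catalysed decarboxylative O-allylation (Tsuji–Trost; Pd(PPh3)4, tert-butyl 2-methylbut-3-en-2-yl carbonate, THF, 0 °C) would let the phenoxide attack the more substituted terminus of the π-(1,1-dimethylallyl)palladium complex under kinetic control. This gives the tertiary allyl ether 5 directly, so neither the propargylic substitution nor the semihydrogenation is needed; no compound outside the list is formed (F0).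

**Further compounds**
F1 | step 10 | potassium (E)-[4-hydroxy-3-(methoxymethoxy)styryl]trifluoroborate | [K+].F[B-](F)(F)/C=C/c1ccc(O)c(OCOC)c1
F2 | step 10 | 2-[4-hydroxy-3-(methoxymethoxy)phenyl]-5,7-bis(methoxymethoxy)-8-(3-methylbut-2-en-1-yl)-2H-chromene (racemic) | CC(C)=CCc1c(OCOC)cc(OCOC)c2c1OC(c1ccc(O)c(OCOC)c1)C=C2
F3 | step 12 | (2R,3S)-3,5,7,3',4'-pentakis-O-(trimethylsilyl)-8-prenylcatechin | CC(C)=CCc1c(O[Si](C)(C)C)cc(O[Si](C)(C)C)c2c1O[C@H](c1ccc(O[Si](C)(C)C)c(O[Si](C)(C)C)c1)[C@@H](O[Si](C)(C)C)C2
F0 | step 2 | none | none
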